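## Structural features

The target is a flavone: a 4H-chromen-4-one in which resorcinol-type ring A (OH at C5 and C7, CH at C6 and C8) is fused to pyranone ring C along the C4a–C8a bond. Ring C carries a 4-hydroxy-2-methoxyphenyl group (ring B) at C2 and a 3-methylbut-2-enyl (prenyl) chain at C3. There is no stereocentre, and the side-chain alkene ends in two identical methyl groups, so no stereochemical relationship has to be set. The C2=C3 bond is fully substituted and crowded: the prenyl CH2 lies between the C4 carbonyl and an ortho-substituted aryl ring that is twisted out of plane. The fragile elements are the prenyl double bond (Markovnikov addition of protic acid, cationic cyclisation, hydrogenation), the three free phenols (the C5 hydroxyl is chelated to the C4 carbonyl) and the pyranone, which hard nucleophiles can open. The real difficulty is telling four oxygens apart: one methyl ether at C2' must persist while C5, C7 and C4' end as free OH, and the unmasking must not touch the prenyl group. The key step uses the 1,3-dioxygenated pattern of ring A. C5(OH), C6(H), C7(O) and C8(H) map onto a ketene carbonyl carbon, the two carbons of an alkoxyethyne and the ketene alpha carbon, and these are stitched onto the C8a=C4a edge of a preformed pyranone. This leaves C5–OH free and C7–O as a cleavable ether, both distinct from the C2' methyl ether.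

## Logic of the disconnections

22 is traced to 20 by re-attaching two temporary groups, a tert-butyl ether on O7 and a silyl ether on O4'. The C2' methyl ether is then the only permanent O-substituent and nothing else changes. The forward step must cleave an O–C(tert-alkyl) bond and an O–Si bond without protonating the prenyl alkene, which calls for an aprotic, buffered ether exchange followed by fluoride.

20 is cut at C4a–C5, C5–C6 and C7–C8, which removes the whole of ring A and gives 11 and 15. The cut is made here because the resorcinol pattern is exactly what a ketene and an ynol ether deliver, and because all the crowding around C2=C3 then sits in a monocyclic pyranone that is easy to assemble. The forward step must generate a ketene next to a basic pyranone carbonyl, add it to 15 with the oxygen-bearing carbon going to C8, and then close onto the only available ring CH.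

15 is cut at its O–C(sp) bond and traced to 12. A two-carbon chloroalkene is used because both chlorine-bearing carbons can be taken to the alkyne oxidation level in one flask. The forward sequence needs low temperature throughout, since 15 is thermally labile.

11 is traced through 10 to 9 by cutting the C–Cl bond and then the bond between the side-chain CH2 (future C8) and the carboxyl carbon (future C5). This reduces the side chain to a methyl group whose protons are vinylogously acidic. The forward carboxylation must be regioselective for that methyl group, and the acid and its chloride must be made and handled without heat or mineral acid.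

9 is opened at one ring C–O bond to triketone 8, and 8 is cut between C4a and C8a into 6 and the two-carbon acyl donor 7. This turns the heterocycle into a linear 1,3,5-tricarbonyl chain, the standard pyranone precursor. The forward step needs a dianion that reacts only at its terminal carbon and a ring closure that is not acid-promoted, because a prenyl group next to an enol closes to a dihydropyran in acid.

6 is cut at the bond between C3 and the prenyl CH2 to give 4 and 5. The central carbon of a 1,3-diketone is the most reliable site for attaching an allylic halide; the forward step must favour C- over O-alkylation and stop at one alkylation.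

4 is cut at C3–C4 into 2 and the acetyl donor 3, and 2 is traced to 1 by removing the silyl group. The forward acylation must avoid hot alkoxide, which would threaten an aryl silyl ether para to a carbonyl group.

## Other disconnections considered

Alternative 1: The cut runs through O1–C8a and C4–C4a, so ring A arrives as an aryne and everything else as the α-prenylcinnamic acid A2.
- Forward key step: CsF would release the aryne from the ortho-silylaryl triflate A3. The carboxylate of A2 should add through oxygen at the aryne carbon remote from the flanking alkoxy group. The aryl anion formed next to that alkoxy group should then take the acyl group, giving the ortho-hydroxyaryl ketone A1.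
- In its favour: aryne insertion into a carboxylic acid C–O bond is an established reaction type. On this point the alternative is better than the chosen plan, whose key step extends known chemistry to a new ring. The usual regiochemical bias of 3-alkoxyarynes would give exactly the 2'-hydroxy-4',6'-dioxygenated ketone, and the route is convergent.
- Against it here: A1 is still an open-chain chalcone. Ring C must be closed afterwards by an oxidative cyclisation to the tris(methoxymethyl) ether A4, and the prenyl alkene and the α-substituted enone may not tolerate that oxidation. The acetal groups then need protic acid, the reagent the prenyl group tolerates least. Protonation of the aryl anion by the acid proton, which leads to O-arylation without acyl transfer, is a plausible competing path.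
- Comparison: on structure, the chosen plan forms the crowded C2=C3 bond early on a simple pyranone and ends with an acid-free unmasking. On mechanism, both rely on polarity-controlled regiochemistry. On step economy the two are about equal.

Alternative 2: The cut runs through C3–C4 and O1–C2, dividing the molecule into the salicylaldehyde A5 and the aryl alkyne A6, which already carries the prenyl chain.
- Forward key step: [Cp*RhCl2]2 would activate the formyl C–H bond of A5 with the phenoxide as directing group. A6 would insert into the acyl–rhodium bond with the aryl-bearing carbon next to the metal, and C–O reductive elimination would close ring C to A4. Cu(OAc)2 would return monovalent rhodium to the trivalent state.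
- In its favour: this is the shortest plan, with the whole skeleton assembled in one step from two small pieces. It is clearly better than the chosen plan on step economy and convergence. The annulation is a known reaction of salicylaldehydes with internal alkynes, so it is also better on precedent.
- Against it here: A6 is a skipped enyne whose doubly activated CH2 can isomerise to an allene or a conjugated enyne under warm, metal-containing conditions. The formyl group of A5 is flanked by an ortho ether and the alkyne by an ortho-methoxyaryl group, so insertion is hindered. The aryl/alkyl regiochemistry that puts ring B at C2 is expected but not enforced. A4 must again be unmasked with protic acid.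
- Comparison: the chosen plan is longer, but its regiochemistry is fixed by bond polarity with no competing site, and its endgame avoids acid.

Alternative 3: The cut removes ring B; C1'–C2' and C5'–C6' are disconnected to give the 2-ethynylchromone A8 and the oxygenated diene A9.
- Forward key step: a Diels–Alder reaction would join the nucleophilic CH2 terminus of A9 to the alkyne terminus (C5'–C6') and the ketene-acetal carbon to the inner alkyne carbon (C1'–C2'). Loss of one methoxy group as the alcohol and of the silyl group on work-up would aromatise the adduct to A7.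
- In its favour: the 2'-OMe/4'-OH pattern is created directly with the C4' hydroxyl free and no protecting group on ring B, which is better than the chosen plan. Regiochemistry is again set by polarity. Cycloaddition–aromatisation of such dienes with acetylenic ketones and esters is known, so on precedent the two plans are about equal: each stretches a known process to a chromone-type partner.
- Against it here: the triple bond of A8 is activated only vinylogously through C2 and is shielded by the C3 prenyl group. The cycloaddition would need heat that the labile diene A9 may not survive, and conjugate attack without ring closure is a plausible diversion. A8 needs a complete chromone synthesis with the prenyl group and a C2 alkynylation before the key step, so the route is at best equal in length. The ring A ethers of A7 need protic acid.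
- Comparison: the chosen plan uses a more electrophilic partner (a ketene) with a strongly polarised ynol ether, and keeps acid away from the prenyl group.

Key step: step 8

Remark (assumptions): flavone numbering is used for all intermediates (the pyranone methyl carbon is the future C8). Compounds 1, 3, 5, 7 and 12 and all reagents are taken to be purchasable. The atom mapping of the benzannulation (acyl carbon to C5, alkyne CH to C6, alkyne C–O to C7, methylene to C8) reproduces the 5-OH/7-OR pattern, so the skeletons of 11 and 20 need no correction. The improvements are confined to reagents: neutral acid chloride formation, non-acidic pyranone closure, and a buffered aprotic endgame in one flask.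

## Route

Step 1
Reactants: 1 1-(4-hydroxy-2-methoxyphenyl)ethan-1-one
Product: 2 1-[2-methoxy-4-(triisopropylsilyloxy)phenyl]ethan-1-one
Conditions: i-Pr3SiCl, imidazole, DMF, rt
Reagents that add atoms: chlorotriisopropylsilane, CC(C)[Si](Cl)(C(C)C)C(C)C
Why: Imidazole-promoted silylation of a phenol; the hindered aryl silyl ether should withstand the amide bases, the mild Lewis acid and the carbonate of the later steps and is removed by fluoride at the end.

Step 2
Reactants: 2 1-[2-methoxy-4-(triisopropylsilyloxy)phenyl]ethan-1-one; 3 1-acetyl-1H-benzotriazole
Product: 4 1-[2-methoxy-4-(triisopropylsilyloxy)phenyl]butane-1,3-dione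
Conditions: MgBr2·OEt2, i-Pr2NEt, CH2Cl2, rt; dilute aqueous acid work-up
Reagents that add atoms: none
Why: Crossed Claisen acylation by soft enolisation: MgBr2 chelates the aryl ketone so the hindered amine can enolise it, and the magnesium enolate is C-acylated by the acyl benzotriazole. The product stays bound as a magnesium diketonate, which should stop further acylation and keeps alkoxide away from the aryl silyl ether.

Step 3
Reactants: 4 1-[2-methoxy-4-(triisopropylsilyloxy)phenyl]butane-1,3-dione; 5 1-bromo-3-methylbut-2-ene (prenyl bromide)
Product: 6 1-[2-methoxy-4-(triisopropylsilyloxy)phenyl]-2-(3-methylbut-2-en-1-yl)butane-1,3-dione (racemic, enolisable)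
Conditions: K2CO3, acetone, rt to 40 °C
Reagents that add atoms: none
Why: C-alkylation of a 1,3-diketone by SN2 attack of the potassium diketonate on the primary allylic bromide. One equivalent of halide at moderate temperature should limit O-alkylation and double alkylation, and anhydrous carbonate leaves the silyl ether alone.

Step 4
Reactants: 6 1-[2-methoxy-4-(triisopropylsilyloxy)phenyl]-2-(3-methylbut-2-en-1-yl)butane-1,3-dione; 7 N-methoxy-N-methylacetamide
Product: 9 2-[2-methoxy-4-(triisopropylsilyloxy)phenyl]-6-methyl-3-(3-methylbut-2-en-1-yl)-4H-pyran-4-one, via triketone 8 (not isolated)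
Conditions: LiN(i-Pr)2 (2.3 equiv), THF, −78 to 0 °C; 7, −78 to 0 °C; AcOH quench; crude 8, PPh3, CCl4, THF, rt
Reagents that add atoms: none
Why: Two equivalents of amide base give the 1,3-diketone dianion, which is acylated at its terminal carbon by the Weinreb amide (stable tetrahedral adduct, no over-addition) to give triketone 8. Triphenylphosphine–tetrachloromethane then activates one enol oxygen as an oxyphosphonium salt and the other enol oxygen closes the six-membered ring by addition–elimination, a cyclodehydration that needs no strong acid, so the prenyl group should not be drawn into a dihydropyran closure.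

Step 5
Reactants: 9 2-[2-methoxy-4-(triisopropylsilyloxy)phenyl]-6-methyl-3-(3-methylbut-2-en-1-yl)-4H-pyran-4-one
Product: 10 2-{6-[2-methoxy-4-(triisopropylsilyloxy)phenyl]-5-(3-methylbut-2-en-1-yl)-4-oxo-4H-pyran-2-yl}acetic acid
Conditions: LiN(SiMe3)2, THF, −78 °C; cannulate into CO2-saturated THF, −78 °C; cold 0.5 M HCl to pH 3; concentrate below 20 °C
Reagents that add atoms: carbon dioxide, O=C=O
Why: Lateral (vinylogous) deprotonation of the 2-methyl-4-pyranone gives an extended enolate that is carboxylated at the exocyclic carbon. Inverse addition into excess CO2 and a cold, mildly acidic work-up should limit proton exchange and decarboxylation of the vinylogous β-keto acid.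

Step 6
Reactants: 10 2-{6-[2-methoxy-4-(triisopropylsilyloxy)phenyl]-5-(3-methylbut-2-en-1-yl)-4-oxo-4H-pyran-2-yl}acetic acid
Product: 11 2-{6-[2-methoxy-4-(triisopropylsilyloxy)phenyl]-5-(3-methylbut-2-en-1-yl)-4-oxo-4H-pyran-2-yl}acetyl chloride
Conditions: 1-chloro-N,N,2-trimethylprop-1-en-1-amine (Ghosez reagent), CH2Cl2, 0 °C to rt; solvent exchanged for toluene, used crude
Reagents that add atoms: 1-chloro-N,N,2-trimethylprop-1-en-1-amine, CC(C)=C(Cl)N(C)C
Why: The α-chloroenamine converts the acid into the acid chloride under neutral conditions, releasing an inert amide and no hydrogen chloride, so neither the prenyl double bond nor the basic pyranone carbonyl meets acid.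

Step 7
Reactants: 12 1,1,2-trichloroethene
Product: 15 tert-butoxyethyne, via (E)-1-tert-butoxy-1,2-dichloroethene 13 (not isolated), via lithium tert-butoxyethynide 14 (not isolated)
Conditions: KOt-Bu (1.1 equiv), THF, −40 °C to rt; n-BuLi (2.2 equiv), −78 to −40 °C; MeOH, −78 °C; aqueous work-up, distil below 40 °C under reduced pressure, store cold
Reagents that add atoms: potassium tert-butoxide, CC(C)(C)[O-].[K+]
Why: One-pot ynol ether synthesis: base-induced elimination–addition converts the trichloroalkene into dichlorovinyl ether 13, two equivalents of butyllithium effect dehydrochlorination and chlorine–lithium exchange to acetylide 14, and methanol protonates it. The product is kept cold because tert-butyl ynol ethers lose 2-methylpropene by a retro-ene reaction on warming.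

Step 8
Reactants: 11 2-{6-[2-methoxy-4-(triisopropylsilyloxy)phenyl]-5-(3-methylbut-2-en-1-yl)-4-oxo-4H-pyran-2-yl}acetyl chloride; 15 tert-butoxyethyne
Product: 20 7-tert-butoxy-5-hydroxy-2-[2-methoxy-4-(triisopropylsilyloxy)phenyl]-3-(3-methylbut-2-en-1-yl)-4H-chromen-4-one, via pyranonylketene 16 (not isolated), via 3-tert-butoxy-4-pyranonylcyclobutenone 17 (not isolated), via dienylketene 18 (not isolated), via 4aH-chromene-4,5-dione tautomer 19 (not isolated)
Conditions: 15 (3 equiv), Et3N (1.3 equiv, slow addition), toluene, 0 °C to rt; filter, remove excess 15 in vacuo at rt; toluene, 90 °C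
Reagents that add atoms: none
Why: Proposed new method: triethylamine should dehydrochlorinate 11 to ketene 16, whose electrophilic carbonyl carbon is attacked by the nucleophilic terminal CH of ynol ether 15 in a polar, asynchronous [2+2] cycloaddition that forms C5–C6 and C7–C8 and gives cyclobutenone 17; the closest known reaction type is the benzannulation of arylketenes or vinylketenes with alkoxyalkynes, which gives 3-alkoxy-1-naphthols and resorcinol monoethers, and a 4-pyranon-2-yl ketene is an untested partner in it. On heating, 17 should open reversibly by a four-electron conrotatory process (cleavage of the former ketene C=C bond, C5–C8) to dienylketene 18; only the isomer with the pyranone turned inward, cis to the ketene arm, can go on, and the outward isomer simply recloses. Ring A is closed by a thermal six-electron disrotatory electrocyclisation in which the ketene carbon bonds to the pyranone CH carbon (C4a–C5) to give dienone 19. The C4a hydrogen of 19 lies between two carbonyl groups, so tautomerisation to phenol 20 should follow at once. No stereocentre remains in 20; C4 of 17 and C4a of 19 are transient and racemic. The selectivity needed is the orientation of the [2+2] step, and it is secured by the polarisation of the ynol ether: its oxygen-bearing carbon bonds to the ketene alpha carbon, which puts the ether at C7 and the carbonyl-derived hydroxyl at C5. The electrocyclisation has no choice of site, because the other neighbour of C8a is the ring oxygen, and the pyranone C3 carbon is the nucleophilic alpha carbon of a vinylogous ester, a polarity match for the ketene carbon. Excess 15 is removed before heating so that its retro-ene fragmentation cannot release ketene into the mixture.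

Step 9
Reactants: 20 7-tert-butoxy-5-hydroxy-2-[2-methoxy-4-(triisopropylsilyloxy)phenyl]-3-(3-methylbut-2-en-1-yl)-4H-chromen-4-one
Product: 22 5,7-dihydroxy-2-(4-hydroxy-2-methoxyphenyl)-3-(3-methylbut-2-en-1-yl)-4H-chromen-4-one, via 5,7-bis(trimethylsilyl) ether 21 (not isolated)
Conditions: Me3SiOTf (4 equiv), 2,6-lutidine (6 equiv), CH2Cl2, 0 °C to rt; then n-Bu4NF (8 equiv), AcOH (8 equiv), THF, 0 °C to rt
Reagents that add atoms: none
Why: Silyl triflate-mediated exchange of a tert-butyl ether for a silyl ether: O-silylation is followed by loss of the tert-butyl cation as 2-methylpropene, and is helped by silylation of the C4 carbonyl, which makes the C7 ether a phenylogous tert-butyl ester. The hindered pyridine keeps the medium free of protic acid, so the prenyl group and the aryl methyl ether should be untouched. Buffered fluoride then cleaves the two trimethylsilyl ethers and the triisopropylsilyl ether in the same flask.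

## Compound list

1 | 1-(4-hydroxy-2-methoxyphenyl)ethan-1-one | CC(=O)c1ccc(O)cc1OC | starting material
2 | 1-[2-methoxy-4-(triisopropylsilyloxy)phenyl]ethan-1-one | CC(=O)c1ccc(O[Si](C(C)C)(C(C)C)C(C)C)cc1OC | intermediate
3 | 1-acetyl-1H-benzotriazole | CC(=O)n1nnc2ccccc21 | starting material
4 | 1-[2-methoxy-4-(triisopropylsilyloxy)phenyl]butane-1,3-dione | CC(=O)CC(=O)c1ccc(O[Si](C(C)C)(C(C)C)C(C)C)cc1OC | intermediate
5 | 1-bromo-3-methylbut-2-ene (prenyl bromide) | CC(C)=CCBr | starting material
6 | 1-[2-methoxy-4-(triisopropylsilyloxy)phenyl]-2-(3-methylbut-2-en-1-yl)butane-1,3-dione (racemic) | CC(=O)C(CC=C(C)C)C(=O)c1ccc(O[Si](C(C)C)(C(C)C)C(C)C)cc1OC | intermediate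
7 | N-methoxy-N-methylacetamide | CC(=O)N(C)OC | starting material
8 | 1-[2-methoxy-4-(triisopropylsilyloxy)phenyl]-2-(3-methylbut-2-en-1-yl)hexane-1,3,5-trione (racemic) | CC(=O)CC(=O)C(CC=C(C)C)C(=O)c1ccc(O[Si](C(C)C)(C(C)C)C(C)C)cc1OC | intermediate (not isolated)
9 | 2-[2-methoxy-4-(triisopropylsilyloxy)phenyl]-6-methyl-3-(3-methylbut-2-en-1-yl)-4H-pyran-4-one | COc1cc(O[Si](C(C)C)(C(C)C)C(C)C)ccc1-c1oc(C)cc(=O)c1CC=C(C)C | intermediate
10 | 2-{6-[2-methoxy-4-(triisopropylsilyloxy)phenyl]-5-(3-methylbut-2-en-1-yl)-4-oxo-4H-pyran-2-yl}acetic acid | COc1cc(O[Si](C(C)C)(C(C)C)C(C)C)ccc1-c1oc(CC(=O)O)cc(=O)c1CC=C(C)C | intermediate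
11 | 2-{6-[2-methoxy-4-(triisopropylsilyloxy)phenyl]-5-(3-methylbut-2-en-1-yl)-4-oxo-4H-pyran-2-yl}acetyl chloride | COc1cc(O[Si](C(C)C)(C(C)C)C(C)C)ccc1-c1oc(CC(=O)Cl)cc(=O)c1CC=C(C)C | intermediate
12 | 1,1,2-trichloroethene | ClC=C(Cl)Cl | starting material
13 | (E)-1-tert-butoxy-1,2-dichloroethene | CC(C)(C)O/C(Cl)=C\Cl | intermediate (not isolated)
14 | lithium tert-butoxyethynide | [Li]C#COC(C)(C)C | intermediate (not isolated)
15 | tert-butoxyethyne | CC(C)(C)OC#C | intermediate
16 | 2-{6-[2-methoxy-4-(triisopropylsilyloxy)phenyl]-5-(3-methylbut-2-en-1-yl)-4-oxo-4H-pyran-2-yl}ethen-1-one (ketene) | O=C=Cc1cc(=O)c(CC=C(C)C)c(-c2ccc(O[Si](C(C)C)(C(C)C)C(C)C)cc2OC)o1 | intermediate (not isolated)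
17 | 3-tert-butoxy-4-{6-[2-methoxy-4-(triisopropylsilyloxy)phenyl]-5-(3-methylbut-2-en-1-yl)-4-oxo-4H-pyran-2-yl}cyclobut-2-en-1-one (racemic) | O=C1C=C(OC(C)(C)C)C1c1cc(=O)c(CC=C(C)C)c(-c2ccc(O[Si](C(C)C)(C(C)C)C(C)C)cc2OC)o1 | intermediate (not isolated)
18 | (3E)-3-tert-butoxy-4-{6-[2-methoxy-4-(triisopropylsilyloxy)phenyl]-5-(3-methylbut-2-en-1-yl)-4-oxo-4H-pyran-2-yl}buta-1,3-dien-1-one (ketene arm cis to the pyranone) | O=C=C/C(OC(C)(C)C)=C\c1cc(=O)c(CC=C(C)C)c(-c2ccc(O[Si](C(C)C)(C(C)C)C(C)C)cc2OC)o1 | intermediate (not isolated)
19 | 7-tert-butoxy-2-[2-methoxy-4-(triisopropylsilyloxy)phenyl]-3-(3-methylbut-2-en-1-yl)-4aH-chromene-4,5-dione (racemic at C4a) | COc1cc(O[Si](C(C)C)(C(C)C)C(C)C)ccc1C1=C(CC=C(C)C)C(=O)C2C(=O)C=C(OC(C)(C)C)C=C2O1 | intermediate (not isolated)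
20 | 7-tert-butoxy-5-hydroxy-2-[2-methoxy-4-(triisopropylsilyloxy)phenyl]-3-(3-methylbut-2-en-1-yl)-4H-chromen-4-one | COc1cc(O[Si](C(C)C)(C(C)C)C(C)C)ccc1-c1oc2cc(OC(C)(C)C)cc(O)c2c(=O)c1CC=C(C)C | intermediate
21 | 2-[2-methoxy-4-(triisopropylsilyloxy)phenyl]-3-(3-methylbut-2-en-1-yl)-5,7-bis(trimethylsilyloxy)-4H-chromen-4-one | COc1cc(O[Si](C(C)C)(C(C)C)C(C)C)ccc1-c1oc2cc(O[Si](C)(C)C)cc(O[Si](C)(C)C)c2c(=O)c1CC=C(C)C | intermediate (not isolated)
22 | 5,7-dihydroxy-2-(4-hydroxy-2-methoxyphenyl)-3-(3-methylbut-2-en-1-yl)-4H-chromen-4-one | COc1cc(O)ccc1-c1oc2cc(O)cc(O)c2c(=O)c1CC=C(C)C | target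

## Step count and least certain steps

Total step count: 9. Longest linear sequence: 8 steps (steps 1 to 6, 8 and 9, from 1 to 22); step 7 is a one-step side branch.

Step 8 (key step, proposed new method). The most likely failures are consumption of the ketene by dimerisation or by acylation at the basic pyranone carbonyl before it meets 15, and unproductive ring opening of 17 in which only the outward isomer forms and recloses, because a pyranone CH is a poorer terminus for the six-electron closure than a benzene or vinyl carbon. The fallback uses known flavone chemistry (enolate acylation, diketone alkylation, cyclodehydration); it sets out from 2 and returns to the route at 22. Purchased 5,7-dihydroxy-2,2-dimethyl-4H-1,3-benzodioxin-4-one F1 would be silylated (t-BuMe2SiOTf, 2,6-lutidine, CH2Cl2) to 5,7-bis(tert-butyldimethylsilyloxy)-2,2-dimethyl-4H-1,3-benzodioxin-4-one F2. The lithium enolate of 2 (LiN(SiMe3)2, THF, −78 °C) should open F2 at the lactone carbonyl with loss of acetone to give 1-[2,4-bis(tert-butyldimethylsilyloxy)-6-hydroxyphenyl]-3-[2-methoxy-4-(triisopropylsilyloxy)phenyl]propane-1,3-dione F3. C-prenylation with 5 (K2CO3, acetone) should give 1-[2,4-bis(tert-butyldimethylsilyloxy)-6-hydroxyphenyl]-3-[2-methoxy-4-(triisopropylsilyloxy)phenyl]-2-(3-methylbut-2-en-1-yl)propane-1,3-dione F4, since the chelated phenol is much less reactive than the diketonate. Buffered cyclodehydration (NaOAc, AcOH, 80 °C) should close ring C to 5,7-bis(tert-butyldimethylsilyloxy)-2-[2-methoxy-4-(triisopropylsilyloxy)phenyl]-3-(3-methylbut-2-en-1-yl)-4H-chromen-4-one F5. n-Bu4NF with AcOH would then remove all three silyl groups to give 22; partial loss of a silyl group earlier in this sequence would do no harm.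

Step 5. The most likely failure is loss of carbon dioxide from the vinylogous β-keto acid during acidification or concentration; incomplete carboxylation through proton exchange between the lithiated pyranone and the carboxylate is a second risk. The fallback sets out from 9 and returns at 11 without ever liberating the free acid. After lithiation and carboxylation as before, the lithium carboxylate would be silylated in the flask with t-BuMe2SiCl to give tert-butyldimethylsilyl 2-{6-[2-methoxy-4-(triisopropylsilyloxy)phenyl]-5-(3-methylbut-2-en-1-yl)-4-oxo-4H-pyran-2-yl}acetate F6. Oxalyl chloride with catalytic DMF in CH2Cl2 at 0 °C should convert this silyl ester into 11 under neutral conditions, expelling the silyl chloride.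

Step 4. The most likely failure is proton transfer between the dianion and the amide (enolisation instead of addition), which returns 6; chlorination of an enol or participation of the prenyl group during ring closure is a lesser risk. The fallback replaces the acylation by aldol addition and oxidation; it sets out from 6 and returns at 8. The dianion of 6 (LiN(i-Pr)2, THF, −78 °C) would be added to acetaldehyde to give 5-hydroxy-1-[2-methoxy-4-(triisopropylsilyloxy)phenyl]-2-(3-methylbut-2-en-1-yl)hexane-1,3-dione F7 as a mixture of diastereomers. Dess–Martin periodinane (NaHCO3, CH2Cl2) should oxidise the secondary alcohol to 8, which is closed to 9 as in step 4.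

Step 9. The most likely failures are sluggish ionisation of the weakly basic aryl tert-butyl ether under the buffered silyl triflate and Friedel–Crafts tert-butylation of the electron-rich ring A by the departing cation. The fallback gives up the one-flask aprotic exchange for stepwise Brønsted acidolysis with a cation trap and isolation of the intermediate; it sets out from 20 and returns at 22. Dilute CF3CO2H in CH2Cl2 at 0 °C with 1,3,5-trimethoxybenzene as scavenger, stopped as soon as 20 is consumed, should give 5,7-dihydroxy-2-[2-methoxy-4-(triisopropylsilyloxy)phenyl]-3-(3-methylbut-2-en-1-yl)-4H-chromen-4-one F8. n-Bu4NF with AcOH in THF then removes the silyl group to give 22. The short, cold, dilute acid exposure is what protects the prenyl alkene in this variant.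

## Further compounds

F1 | step 8 | 5,7-dihydroxy-2,2-dimethyl-4H-1,3-benzodioxin-4-one | CC1(C)OC(=O)c2c(O)cc(O)cc2O1
F2 | step 8 | 5,7-bis(tert-butyldimethylsilyloxy)-2,2-dimethyl-4H-1,3-benzodioxin-4-one | CC1(C)OC(=O)c2c(O[Si](C)(C)C(C)(C)C)cc(O[Si](C)(C)C(C)(C)C)cc2O1
F3 | step 8 | 1-[2,4-bis(tert-butyldimethylsilyloxy)-6-hydroxyphenyl]-3-[2-methoxy-4-(triisopropylsilyloxy)phenyl]propane-1,3-dione | COc1cc(O[Si](C(C)C)(C(C)C)C(C)C)ccc1C(=O)CC(=O)c1c(O)cc(O[Si](C)(C)C(C)(C)C)cc1O[Si](C)(C)C(C)(C)C
F4 | step 8 | 1-[2,4-bis(tert-butyldimethylsilyloxy)-6-hydroxyphenyl]-3-[2-methoxy-4-(triisopropylsilyloxy)phenyl]-2-(3-methylbut-2-en-1-yl)propane-1,3-dione (racemic) | COc1cc(O[Si](C(C)C)(C(C)C)C(C)C)ccc1C(=O)C(CC=C(C)C)C(=O)c1c(O)cc(O[Si](C)(C)C(C)(C)C)cc1O[Si](C)(C)C(C)(C)C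
F5 | step 8 | 5,7-bis(tert-butyldimethylsilyloxy)-2-[2-methoxy-4-(triisopropylsilyloxy)phenyl]-3-(3-methylbut-2-en-1-yl)-4H-chromen-4-one | COc1cc(O[Si](C(C)C)(C(C)C)C(C)C)ccc1-c1oc2cc(O[Si](C)(C)C(C)(C)C)cc(O[Si](C)(C)C(C)(C)C)c2c(=O)c1CC=C(C)C
F6 | step 5 | tert-butyldimethylsilyl 2-{6-[2-methoxy-4-(triisopropylsilyloxy)phenyl]-5-(3-methylbut-2-en-1-yl)-4-oxo-4H-pyran-2-yl}acetate | COc1cc(O[Si](C(C)C)(C(C)C)C(C)C)ccc1-c1oc(CC(=O)O[Si](C)(C)C(C)(C)C)cc(=O)c1CC=C(C)C
F7 | step 4 | 5-hydroxy-1-[2-methoxy-4-(triisopropylsilyloxy)phenyl]-2-(3-methylbut-2-en-1-yl)hexane-1,3-dione (mixture of diastereomers) | CC(O)CC(=O)C(CC=C(C)C)C(=O)c1ccc(O[Si](C(C)C)(C(C)C)C(C)C)cc1OC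
F8 | step 9 | 5,7-dihydroxy-2-[2-methoxy-4-(triisopropylsilyloxy)phenyl]-3-(3-methylbut-2-en-1-yl)-4H-chromen-4-one | COc1cc(O[Si](C(C)C)(C(C)C)C(C)C)ccc1-c1oc2cc(O)cc(O)c2c(=O)c1CC=C(C)C
A1 | alternative 1 | (E)-2'-hydroxy-2-methoxy-4,4',6'-tris(methoxymethoxy)-alpha-(3-methylbut-2-en-1-yl)chalcone | COCOc1ccc(/C=C(\CC=C(C)C)C(=O)c2c(O)cc(OCOC)cc2OCOC)c(OC)c1
A2 | alternative 1 | (2E)-2-{[2-methoxy-4-(methoxymethoxy)phenyl]methylidene}-5-methylhex-4-enoic acid | COCOc1ccc(/C=C(\CC=C(C)C)C(=O)O)c(OC)c1
A3 | alternative 1 | 3,5-bis(methoxymethoxy)-2-(trimethylsilyl)phenyl trifluoromethanesulfonate | COCOc1cc(OCOC)c([Si](C)(C)C)c(OS(=O)(=O)C(F)(F)F)c1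
A4 | alternative 2 | 2-[2-methoxy-4-(methoxymethoxy)phenyl]-5,7-bis(methoxymethoxy)-3-(3-methylbut-2-en-1-yl)-4H-chromen-4-one | COCOc1ccc(-c2oc3cc(OCOC)cc(OCOC)c3c(=O)c2CC=C(C)C)c(OC)c1
A5 | alternative 2 | 2-hydroxy-4,6-bis(methoxymethoxy)benzaldehyde | COCOc1cc(O)c(C=O)c(OCOC)c1
A6 | alternative 2 | 2-methoxy-4-(methoxymethoxy)-1-(5-methylhex-4-en-1-yn-1-yl)benzene | COCOc1ccc(C#CCC=C(C)C)c(OC)c1
A7 | alternative 3 | 2-(4-hydroxy-2-methoxyphenyl)-5,7-bis(methoxymethoxy)-3-(3-methylbut-2-en-1-yl)-4H-chromen-4-one | COCOc1cc(OCOC)c2c(=O)c(CC=C(C)C)c(-c3ccc(O)cc3OC)oc2c1
A8 | alternative 3 | 2-ethynyl-5,7-bis(methoxymethoxy)-3-(3-methylbut-2-en-1-yl)-4H-chromen-4-one | COCOc1cc(OCOC)c2c(=O)c(CC=C(C)C)c(C#C)oc2c1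
A9 | alternative 3 | 1,1-dimethoxy-3-(trimethylsilyloxy)buta-1,3-diene | COC(OC)=CC(=C)O[Si](C)(C)C
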